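Between the last reading at 6.00 h and the asked 12 h, intermediate A in this flask, charged with 20 mM substrate, may pass its peak, and the noon readings allow an estimate of where that peak lies.

noon run (percent of the substrate charged)

| time / h | product / % | substrate / % | intermediate C / % | intermediate A / % | intermediate B / % |
|---|---|---|---|---|---|
| 0.500 | 0 | 88 | 1 | 5 | 3 |
| 0.833 | 3 | 82 | 2 | 12 | 7 |
| 1.50 | 2 | 72 | 1 | 14 | 8 |
| 3.00 | 0 | 59 | 1 | 27 | 10 |
| 6.00 | 3 | 40 | 1 | 42 | 6 |

(standard deviation of a reading: 1.5 percentage points)

1. the species in which most of what was charged as substrate, at 12 h sits (intermediate B / intermediate C / intermediate A / product / substrate)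
2. the largest share itself, whichever of these holds it, in percent of the substrate charged

Substrate and intermediate B are taken as one pool feeding intermediate A, and the zero of the scale is [intermediate A] equal to what the pool has given up, with no loss from intermediate A. At 6.00 h the readings put the pool's loss at 54.0%, but [intermediate A] reads 42%, so by these readings 12.0% has left. Dividing that by the area under the [intermediate A] readings, 1.47 h in charge-hours, gives the drain constant κ, the overall first-order loss constant of intermediate A: 0.0816 h⁻¹.

The pool falls with λ = 0.129 h⁻¹, and the reading at 3.00 h gives 0.124 h⁻¹. As a share of the charge, [intermediate A] = λ/(κ−λ)·(exp(−λt) − exp(−κt)), which in this reckoning peaks at 9.64 h. This reckoning gives 44.4% at 12 h, against 42% read at 6.00 h. It leaves the pool 21.3% and puts 34.3% beyond intermediate A, so it names intermediate A as holding the most, with more than either of these. The two stand close because feed beats drain at the earlier time, 0.0595 h⁻¹ against 0.0343 h⁻¹, and loses at the later one, 0.0274 h⁻¹ against 0.0362 h⁻¹.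

The forecast names the same species and a different share, intermediate A at 60%: “Intermediate A therefore takes nearly everything else”.

The flask gives intermediate A at 43.2%.

    substrate → intermediate A (k = 3.91 × 10⁻⁵ s⁻¹)
    substrate ⇌ intermediate B (K = 0.130, k = 3.08 × 10⁻⁵ s⁻¹)
    intermediate A → product (k = 3.76 × 10⁻⁶ s⁻¹)
    intermediate A ⇌ intermediate C (K = 1.39, k = 6.52 × 10⁻⁷ s⁻¹)
    intermediate B → intermediate A (k = 4.12 × 10⁻⁶ s⁻¹)
    intermediate A → decomposed reagent (k = 1.88 × 10⁻⁵ s⁻¹)

That stands 17 percentage points below the forecast and 1.2 points below the reckoning, while decomposed reagent holds 28.1% at 12 h. The flask left until 20 h, with time changed and the charge held, takes the same κ and λ. The reckoning gives it 32.6%, and that flask holds 31.8% intermediate A.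

(The numbers in the tables were computed on assumed constants, and the scatter is random.)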